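**Plan**
- Retrosynthesis: the three MOM ethers come off last. Ring C of the (2S)-flavanone is then cut at O1–C8a and at C4–C4a in one stroke. This leaves a ring-A aryne (C4a≡C8a) and the four-atom unit O1–C2–C3–C4, held as an (S)-β-silyloxy N,N-dimethylamide that carries ring B.
- Enabling feature: C4a and C8a are neighbours in ring A, and ring A is a phloroglucinol (O on C5, C7 and C8a). Its own C8a oxygen can therefore leave as triflate next to a silyl group on C4a. The C5 oxygen beside C4a polarises the aryne, so that O1 goes to C8a and the carbanion, hence the acyl carbon C4, to C4a.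
- Fragment A, forward: phloroglucinol → bis-MOM ether → diethylcarbamate. Three directed ortho-metalations (SiMe3, prenyl, prenyl) fill the ring, then carbamate → phenol → triflate.
- Fragment B, forward: methyl 5-bromovanillate → MOM ether → Stille prenylation → acylation of the dimethylacetamide enolate → asymmetric transfer hydrogenation → O-silylation.
- Rings A and B are bought as benzene rings. Ring C is the only ring made, in the key step, when fluoride joins the two fragments. Acid then frees the three phenols.
- Stereochemistry: the only stereocenter, C2, is set as (S) by Noyori–Ikariya transfer hydrogenation of the β-keto amide. It is carried through because the C2–O1 bond is never broken.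

Key step: step 13

Remark: flavanone numbering is used (O1, C2, C3, C4, C4a, C5 to C8, C8a; ring B primed). Prenyl = 3-methylbut-2-en-1-yl and MOM = methoxymethyl. The descriptor read from the SMILES is (2S). Compound 12 and tributyl(prenyl)stannane are taken to be commercial.

**Step 1**
Reactants: 1 phloroglucinol (benzene-1,3,5-triol)
Product: 2 3,5-bis(methoxymethoxy)phenol
Conditions: MOMCl (2.0 equiv), i-Pr2NEt (2.2 equiv), DMF, 0 °C → rt; chromatography
Reagents that add atoms: chloromethyl methyl ether, COCCl
Why: Williamson-type O-alkylation of the threefold symmetric triphenol with two equivalents of MOMCl should give the bis-ether as the main member of a statistical set, separable by polarity, and the one free OH marks the future C8a oxygen.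

**Step 2**
Reactants: 2 3,5-bis(methoxymethoxy)phenol
Product: 3 3,5-bis(methoxymethoxy)phenyl N,N-diethylcarbamate
Conditions: ClC(O)NEt2 (1.2 equiv), K2CO3, MeCN, reflux
Reagents that add atoms: N,N-diethylcarbamoyl chloride, CCN(CC)C(=O)Cl
Why: O-carbamoylation of a phenol puts the strongest oxygen-based director for ortho-metalation on the oxygen that is to leave later as triflate.

**Step 3**
Reactants: 3 3,5-bis(methoxymethoxy)phenyl N,N-diethylcarbamate
Product: 5 3,5-bis(methoxymethoxy)-2-(trimethylsilyl)phenyl N,N-diethylcarbamate, via aryllithium 4 (not isolated)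
Conditions: s-BuLi (1.1 equiv), TMEDA, THF, −78 °C; then Me3SiCl, −78 °C → rt
Reagents that add atoms: chlorotrimethylsilane, C[Si](C)(C)Cl
Why: Directed ortho-metalation should take place at one of the two equivalent C–H positions flanked by both the carbamate and a MOM ether, where the two directors cooperate, and the silyl chloride traps the anion there (future C4a).

**Step 4**
Reactants: 5 3,5-bis(methoxymethoxy)-2-(trimethylsilyl)phenyl N,N-diethylcarbamate
Product: 7 3,5-bis(methoxymethoxy)-2-(3-methylbut-2-en-1-yl)-6-(trimethylsilyl)phenyl N,N-diethylcarbamate, via aryllithium 6 (not isolated)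
Conditions: s-BuLi (1.1 equiv), TMEDA, THF, −78 °C; then prenyl bromide (1.5 equiv), −78 → −20 °C
Reagents that add atoms: prenyl bromide (1-bromo-3-methylbut-2-ene), CC(C)=CCBr
Why: In this second directed ortho-metalation the carbamate outranks MOM as director, so the remaining carbamate-flanked C–H (future C8) is lithiated rather than the one between the two MOM ethers, and SN2 alkylation by the allylic bromide in the cold should outrun the anionic ortho-Fries shift.

**Step 5**
Reactants: 7 3,5-bis(methoxymethoxy)-2-(3-methylbut-2-en-1-yl)-6-(trimethylsilyl)phenyl N,N-diethylcarbamate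
Product: 9 3,5-bis(methoxymethoxy)-2,4-bis(3-methylbut-2-en-1-yl)-6-(trimethylsilyl)phenyl N,N-diethylcarbamate, via aryllithium 8 (not isolated)
Conditions: s-BuLi (1.2 equiv), TMEDA, THF, −78 °C; then prenyl bromide, −78 °C → rt
Reagents that add atoms: prenyl bromide (1-bromo-3-methylbut-2-ene), CC(C)=CCBr
Why: The third directed ortho-metalation addresses the only ring C–H left (future C6), which two chelating MOM ethers flank, and at −78 °C this complex-induced lithiation should be faster than removal of a benzylic-allylic proton of the prenyl group already present.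

**Step 6**
Reactants: 9 3,5-bis(methoxymethoxy)-2,4-bis(3-methylbut-2-en-1-yl)-6-(trimethylsilyl)phenyl N,N-diethylcarbamate
Product: 10 3,5-bis(methoxymethoxy)-2,4-bis(3-methylbut-2-en-1-yl)-6-(trimethylsilyl)phenol
Conditions: LiAlH4 (2 equiv), THF, reflux; then H2O, 0 °C
Reagents that add atoms: none
Why: Reductive cleavage of an aryl carbamate by hydride frees the hindered phenol, the carbamoyl carbon ending as an N-methyl group, without touching MOM ethers, alkenes or the aryl–silicon bond.

**Step 7**
Reactants: 10 3,5-bis(methoxymethoxy)-2,4-bis(3-methylbut-2-en-1-yl)-6-(trimethylsilyl)phenol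
Product: 11 3,5-bis(methoxymethoxy)-2,4-bis(3-methylbut-2-en-1-yl)-6-(trimethylsilyl)phenyl trifluoromethanesulfonate
Conditions: Tf2O (1.2 equiv), pyridine, CH2Cl2, 0 °C
Reagents that add atoms: trifluoromethanesulfonic anhydride, O=S(=O)(OS(=O)(=O)C(F)(F)F)C(F)(F)F
Why: O-triflation of the phenol completes the o-silylaryl triflate, the standard fluoride-triggered aryne precursor, with silicon on C4a and the leaving group on C8a.

**Step 8**
Reactants: 12 methyl 3-bromo-4-hydroxy-5-methoxybenzoate (methyl 5-bromovanillate)
Product: 13 methyl 3-bromo-5-methoxy-4-(methoxymethoxy)benzoate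
Conditions: MOMCl (1.5 equiv), i-Pr2NEt, CH2Cl2, 0 °C → rt
Reagents that add atoms: chloromethyl methyl ether, COCCl
Why: Williamson-type O-alkylation masks the 4'-phenol with the same acid-labile group as on ring A, so that one final operation frees all three phenols.

**Step 9**
Reactants: 13 methyl 3-bromo-5-methoxy-4-(methoxymethoxy)benzoate
Product: 14 methyl 3-methoxy-4-(methoxymethoxy)-5-(3-methylbut-2-en-1-yl)benzoate
Conditions: Bu3SnCH2CH=CMe2 (1.2 equiv), Pd(PPh3)4 (5 mol %), DMF, 100 °C
Reagents that add atoms: tributyl(3-methylbut-2-en-1-yl)stannane, CCCC[Sn](CCCC)(CCCC)CC=C(C)C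
Why: In this Stille coupling, oxidative addition of zerovalent palladium into the C–Br bond, transmetalation of the allylic stannane and reductive elimination should give the linear prenyl arene under neutral conditions that spare ester and MOM ether.

**Step 10**
Reactants: 14 methyl 3-methoxy-4-(methoxymethoxy)-5-(3-methylbut-2-en-1-yl)benzoate
Product: 15 3-[3-methoxy-4-(methoxymethoxy)-5-(3-methylbut-2-en-1-yl)phenyl]-N,N-dimethyl-3-oxopropanamide
Conditions: LiN(i-Pr)2 and MeC(O)NMe2 (2.2 equiv each), THF, −78 °C; then 14, −78 → 0 °C; then AcOH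
Reagents that add atoms: N,N-dimethylacetamide, CC(=O)N(C)C
Why: In this crossed Claisen-type acylation the lithium enolate of dimethylacetamide attacks the non-enolisable benzoate, and the β-keto amide is shielded from further attack as its enolate until the acid quench.

**Step 11**
Reactants: 15 3-[3-methoxy-4-(methoxymethoxy)-5-(3-methylbut-2-en-1-yl)phenyl]-N,N-dimethyl-3-oxopropanamide
Product: 16 (3S)-3-hydroxy-3-[3-methoxy-4-(methoxymethoxy)-5-(3-methylbut-2-en-1-yl)phenyl]-N,N-dimethylpropanamide
Conditions: RuCl[(S,S)-TsDPEN](p-cymene) (1 mol %), HCO2H/Et3N (5:2), 30 °C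
Reagents that add atoms: none
Why: In the Noyori–Ikariya asymmetric transfer hydrogenation the CH/π contact between the p-cymene ligand and ring B orients the aryl ketone in the six-membered outer-sphere transition state, so the (S,S) catalyst should deliver hydride to the face that gives the (S) carbinol (the sense known for acetophenone), while isolated trisubstituted alkenes are left alone.

**Step 12**
Reactants: 16 (3S)-3-hydroxy-3-[3-methoxy-4-(methoxymethoxy)-5-(3-methylbut-2-en-1-yl)phenyl]-N,N-dimethylpropanamide
Product: 17 (3S)-3-[3-methoxy-4-(methoxymethoxy)-5-(3-methylbut-2-en-1-yl)phenyl]-N,N-dimethyl-3-(trimethylsilyloxy)propanamide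
Conditions: Me3SiCl (1.2 equiv), imidazole, CH2Cl2, 0 °C
Reagents that add atoms: chlorotrimethylsilane, C[Si](C)(C)Cl
Why: Standard O-silylation removes the only acidic proton of the fragment, so that fluoride can later release the alkoxide with no proton source in the flask, and the stereocenter is not involved.

**Step 13**
Reactants: 11 3,5-bis(methoxymethoxy)-2,4-bis(3-methylbut-2-en-1-yl)-6-(trimethylsilyl)phenyl trifluoromethanesulfonate; 17 (3S)-3-[3-methoxy-4-(methoxymethoxy)-5-(3-methylbut-2-en-1-yl)phenyl]-N,N-dimethyl-3-(trimethylsilyloxy)propanamide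
Product: 22 (2S)-5,7-bis(methoxymethoxy)-2-[3-methoxy-4-(methoxymethoxy)-5-(3-methylbut-2-en-1-yl)phenyl]-6,8-bis(3-methylbut-2-en-1-yl)-2,3-dihydro-4H-chromen-4-one, via aryne 18 (not isolated), via potassium alkoxide 19 (not isolated), via arylpotassium 20 (not isolated), via hemiaminal alkoxide 21 (not isolated)
Conditions: 17, KF (4 equiv), 18-crown-6 (4 equiv), THF, −20 °C; 11 (1.2 equiv) added slowly, −20 → 0 °C; then AcOH in THF, −20 °C, then H2O
Reagents that add atoms: none
Why: Proposed new method: fluoride unmasks both partners at once, taking the O-silyl group of 17 to give the proton-free alkoxide 19 and the C-silyl group of 11 to give, with loss of triflate, aryne 18 (C4a≡C8a), whereupon O1 of 19 adds to C8a and the C4a carbanion 20 closes ring C by 6-exo-trig addition to the amide carbonyl carbon C4, giving hemiaminal alkoxide 21, which has no good leaving group and falls apart to ketone 22 and dimethylamine only in the acidic quench. The closest known reaction types are the annulation of arynes with salicylate esters to xanthones (O-addition, then acyl capture of the aryl anion), the insertion of arynes into amide N–C(O) bonds, and ketone synthesis from aryllithiums and tertiary amides through a persistent tetrahedral adduct, but an aliphatic β-oxido amide has not been used as the four-atom partner, hence the label. No lasting stereocenter is made, because the C2–O1 bond of 17 is never broken, so the (S) configuration from step 11 is carried over with retention, and the C4 center of 21 is lost again on collapse. The regioselectivity needed (O1 to C8a, C4 to C4a) is secured by the C5 methoxymethoxy group next to C4a, whose inductive pull distorts the aryne so that nucleophiles attack the distal carbon C8a and the charge builds at C4a, an electronic bias expected to outweigh the steric one of the C8 prenyl group. The chemoselectivity needed is secured by the tertiary amide: its α-hydrogens are too weakly acidic for enolisation, retro-aldol cleavage or quenching of 20, it sets free no alkoxide that would compete for the aryne, and it keeps ring C masked as 21, so the base-sensitive flavanone (E1cB opening to the chalcone would racemise C2) never meets the basic medium. The alkoxide, present at full concentration before the aryne is released, should also outrun ene reactions with prenyl groups of other molecules, and the C8 prenyl group cannot reach the aryne carbons in an ene geometry.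

**Step 14**
Reactants: 22 (2S)-5,7-bis(methoxymethoxy)-2-[3-methoxy-4-(methoxymethoxy)-5-(3-methylbut-2-en-1-yl)phenyl]-6,8-bis(3-methylbut-2-en-1-yl)-2,3-dihydro-4H-chromen-4-one
Product: 23 (2S)-5,7-dihydroxy-2-[4-hydroxy-3-methoxy-5-(3-methylbut-2-en-1-yl)phenyl]-6,8-bis(3-methylbut-2-en-1-yl)-2,3-dihydro-4H-chromen-4-one (CNP0235424.1)
Conditions: conc. HCl (cat.), MeOH, 40 °C
Reagents that add atoms: none
Why: Acid-catalysed acetal exchange with methanol is the usual MOM cleavage for prenylated flavonoids and should free all three phenols, while C2 is safe because flavanones do not open under dilute acid.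

**Compound list**
1 | phloroglucinol | Oc1cc(O)cc(O)c1 | starting material
2 | 3,5-bis(methoxymethoxy)phenol | COCOc1cc(O)cc(OCOC)c1 | intermediate
3 | 3,5-bis(methoxymethoxy)phenyl N,N-diethylcarbamate | CCN(CC)C(=O)Oc1cc(OCOC)cc(OCOC)c1 | intermediate
4 | 2-lithio derivative of 3 (lithium between carbamate and MOM ether) | CCN(CC)C(=O)Oc1cc(OCOC)cc(OCOC)c1[Li] | intermediate
5 | 3,5-bis(methoxymethoxy)-2-(trimethylsilyl)phenyl N,N-diethylcarbamate | CCN(CC)C(=O)Oc1cc(OCOC)cc(OCOC)c1[Si](C)(C)C | intermediate
6 | 6-lithio derivative of 5 | CCN(CC)C(=O)Oc1c([Li])c(OCOC)cc(OCOC)c1[Si](C)(C)C | intermediate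
7 | 3,5-bis(methoxymethoxy)-2-(3-methylbut-2-en-1-yl)-6-(trimethylsilyl)phenyl N,N-diethylcarbamate | CCN(CC)C(=O)Oc1c(CC=C(C)C)c(OCOC)cc(OCOC)c1[Si](C)(C)C | intermediate
8 | 4-lithio derivative of 7 | CCN(CC)C(=O)Oc1c(CC=C(C)C)c(OCOC)c([Li])c(OCOC)c1[Si](C)(C)C | intermediate
9 | 3,5-bis(methoxymethoxy)-2,4-bis(3-methylbut-2-en-1-yl)-6-(trimethylsilyl)phenyl N,N-diethylcarbamate | CCN(CC)C(=O)Oc1c(CC=C(C)C)c(OCOC)c(CC=C(C)C)c(OCOC)c1[Si](C)(C)C | intermediate
10 | 3,5-bis(methoxymethoxy)-2,4-bis(3-methylbut-2-en-1-yl)-6-(trimethylsilyl)phenol | Oc1c(CC=C(C)C)c(OCOC)c(CC=C(C)C)c(OCOC)c1[Si](C)(C)C | intermediate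
11 | 3,5-bis(methoxymethoxy)-2,4-bis(3-methylbut-2-en-1-yl)-6-(trimethylsilyl)phenyl trifluoromethanesulfonate | FC(F)(F)S(=O)(=O)Oc1c(CC=C(C)C)c(OCOC)c(CC=C(C)C)c(OCOC)c1[Si](C)(C)C | intermediate
12 | methyl 3-bromo-4-hydroxy-5-methoxybenzoate | COC(=O)c1cc(Br)c(O)c(OC)c1 | starting material
13 | methyl 3-bromo-5-methoxy-4-(methoxymethoxy)benzoate | COC(=O)c1cc(Br)c(OCOC)c(OC)c1 | intermediate
14 | methyl 3-methoxy-4-(methoxymethoxy)-5-(3-methylbut-2-en-1-yl)benzoate | COC(=O)c1cc(CC=C(C)C)c(OCOC)c(OC)c1 | intermediate
15 | 3-[3-methoxy-4-(methoxymethoxy)-5-(3-methylbut-2-en-1-yl)phenyl]-N,N-dimethyl-3-oxopropanamide | CN(C)C(=O)CC(=O)c1cc(CC=C(C)C)c(OCOC)c(OC)c1 | intermediate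
16 | (3S)-3-hydroxy-3-[3-methoxy-4-(methoxymethoxy)-5-(3-methylbut-2-en-1-yl)phenyl]-N,N-dimethylpropanamide | COc1cc([C@H](CC(=O)N(C)C)O)cc(CC=C(C)C)c1OCOC | intermediate
17 | (3S)-3-[3-methoxy-4-(methoxymethoxy)-5-(3-methylbut-2-en-1-yl)phenyl]-N,N-dimethyl-3-(trimethylsilyloxy)propanamide | COc1cc([C@H](CC(=O)N(C)C)O[Si](C)(C)C)cc(CC=C(C)C)c1OCOC | intermediate
18 | 3,5-bis(methoxymethoxy)-4,6-bis(3-methylbut-2-en-1-yl)benzyne (C4a≡C8a) | C1#CC(OCOC)=C(CC=C(C)C)C(OCOC)=C1CC=C(C)C | intermediate
19 | potassium alkoxide of 16, (S) | COc1cc([C@H](CC(=O)N(C)C)[O-])cc(CC=C(C)C)c1OCOC.[K+] | intermediate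
20 | arylpotassium formed by addition of 19 to C8a of 18 (metal on C4a), (S) | COc1cc([C@H](CC(=O)N(C)C)Oc2c([K])c(OCOC)c(CC=C(C)C)c(OCOC)c2CC=C(C)C)cc(CC=C(C)C)c1OCOC | intermediate
21 | potassium (2S)-4-(dimethylamino)chroman-4-olate precursor of 22 (C4 configuration undefined) | COc1cc([C@@H]2CC([O-])(N(C)C)c3c(OCOC)c(CC=C(C)C)c(OCOC)c(CC=C(C)C)c3O2)cc(CC=C(C)C)c1OCOC.[K+] | intermediate
22 | (2S)-5,7-bis(methoxymethoxy)-2-[3-methoxy-4-(methoxymethoxy)-5-(3-methylbut-2-en-1-yl)phenyl]-6,8-bis(3-methylbut-2-en-1-yl)-2,3-dihydro-4H-chromen-4-one | COc1cc([C@@H]2CC(=O)c3c(OCOC)c(CC=C(C)C)c(OCOC)c(CC=C(C)C)c3O2)cc(CC=C(C)C)c1OCOC | intermediate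
23 | (2S)-5,7-dihydroxy-2-[4-hydroxy-3-methoxy-5-(3-methylbut-2-en-1-yl)phenyl]-6,8-bis(3-methylbut-2-en-1-yl)-2,3-dihydro-4H-chromen-4-one | COc1cc([C@@H]2CC(=O)c3c(O)c(CC=C(C)C)c(O)c(CC=C(C)C)c3O2)cc(CC=C(C)C)c1O | target

**Step count and main risks**
Total step count: 14. Longest linear sequence: 9 (steps 1 to 7, 13, 14).

Most likely to fail, first: step 13.
- Three processes could defeat it. The C4a carbanion may pick up a proton before it reaches the amide carbonyl, so the event stops at O-arylation. The hemiaminal alkoxide may collapse early, which would expose the flavanone to base and erode C2 through ring opening. The aryne may be used up by the solvent or by ene reaction with prenyl groups.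
- The fallback uses known chemistry, sets out from 11 and 16, and comes back at 22.
- With KF/18-crown-6 in THF at −20 °C the free alcohol 16 adds across aryne 18. This is O–H insertion, a known arylation of aliphatic alcohols, under the same regiochemical control by the C5 oxygen. It gives the aryl ether amide F1 with the C2–O bond intact.
- The tertiary amide of F1 is then activated with Tf2O/2-chloropyridine in CH2Cl2 at −78 → 0 °C. The free C4a position, flanked by two oxygens, attacks the activated carbonyl carbon in an intramolecular Vilsmeier–Haack-type acylation. This gives the cyclic iminium triflate F2, which aqueous NaHCO3 hydrolyses to 22.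

Second: step 5.
- The base may remove a benzylic-allylic proton of the prenyl group already present (lateral metalation, followed by carbamoyl migration) instead of the ring proton.
- The fallback replaces carbanion alkylation by cross-coupling, sets out from 2, and comes back at 11.
- NBS (3 equiv, MeCN, 0 °C) fills all three free ring positions to give the tribromophenol F3, and hexamethyldisilazane gives its silyl ether F4.
- n-BuLi (1 equiv, THF, −78 °C) followed by Tf2O brings about, in one flask, bromine–lithium exchange ortho to the silyloxy group, a 1,3 O→C silyl shift (retro-Brook rearrangement, the only irreversible exit for the exchanging anions) and O-triflation. The product is the dibromo silyl triflate F5.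
- A double Stille coupling with tributyl(prenyl)stannane (Pd(P(t-Bu)3)2, toluene, 90 °C, bromide reacting before the hindered triflate) gives 11. No prenyl group ever meets an organolithium base.

Third: step 14.
- Brønsted acid may add the freed phenols at O5, O7 or O4' across the neighbouring prenyl double bonds (chroman formation) or hydrate these alkenes.
- The fallback exchanges the protecting groups without protic acid, sets out from 22, and comes back at 23.
- Me3SiOTf/2,2'-bipyridyl in CH2Cl2 at 0 °C turns the three aryl MOM ethers into silyl ethers, the methoxymethyl unit being taken up by the bipyridyl. This gives the tris(trimethylsilyl) ether F6.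
- Water at neutral pH then hydrolyses F6 to 23.

**Further compounds**
F1 | step 13 | (3S)-3-[3,5-bis(methoxymethoxy)-2,4-bis(3-methylbut-2-en-1-yl)phenoxy]-3-[3-methoxy-4-(methoxymethoxy)-5-(3-methylbut-2-en-1-yl)phenyl]-N,N-dimethylpropanamide | COc1cc([C@H](CC(=O)N(C)C)Oc2cc(OCOC)c(CC=C(C)C)c(OCOC)c2CC=C(C)C)cc(CC=C(C)C)c1OCOC
F2 | step 13 | (2S)-4-(dimethyliminio) analogue of 22, triflate salt | COc1cc([C@@H]2CC(=[N+](C)C)c3c(OCOC)c(CC=C(C)C)c(OCOC)c(CC=C(C)C)c3O2)cc(CC=C(C)C)c1OCOC.[O-]S(=O)(=O)C(F)(F)F
F3 | step 5 | 2,4,6-tribromo-3,5-bis(methoxymethoxy)phenol | Oc1c(Br)c(OCOC)c(Br)c(OCOC)c1Br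
F4 | step 5 | [2,4,6-tribromo-3,5-bis(methoxymethoxy)phenoxy]trimethylsilane | C[Si](C)(C)Oc1c(Br)c(OCOC)c(Br)c(OCOC)c1Br
F5 | step 5 | 2,4-dibromo-3,5-bis(methoxymethoxy)-6-(trimethylsilyl)phenyl trifluoromethanesulfonate | FC(F)(F)S(=O)(=O)Oc1c(Br)c(OCOC)c(Br)c(OCOC)c1[Si](C)(C)C
F6 | step 14 | 5,7,4'-tris(trimethylsilyl) ether of 23, (2S) | COc1cc([C@@H]2CC(=O)c3c(O[Si](C)(C)C)c(CC=C(C)C)c(O[Si](C)(C)C)c(CC=C(C)C)c3O2)cc(CC=C(C)C)c1O[Si](C)(C)C
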